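The butenolide carbonyl C2 lies between C3 and the ring oxygen O1, so the lactone maps onto carbon monoxide plus a (Z)-β-iodoenone (C3–I, C4–H, ketone C5 with an enolisable CH2); the strategy rests on this feature.
The central disubstituted alkene of the polyene is cut by a Wittig reaction between a ring A C17 enyne-dienyl tributylphosphonium salt and the butenolide dienal.
The iodoenone comes from an ynone by hydroiodination; the ynone comes from Sonogashira union of a ring B (E)-vinyl iodide with a prenol-derived alkynol, then oxidation.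
The ring B triol comes from hydroxyl-directed syn-epoxidation of an ethynylcyclohexenol and trans-diaxial hydrolysis at ring B C5; both carbocycles derive from ketoisophorone through the two enantiomers of its C4 carbinol.
Ring order: rings A and B are carried over from ketoisophorone; the butenolide is the only ring formed in the route.

Key step: step 20

Remark: the SMILES gives ring A the zeaxanthin-type (R) carbinol but ring B the triol 3R,5S,6S (carotenoid numbering), whose carbinol carbon has the opposite spatial sense, so the two rings are made from the two enantiomers of 4-hydroxy-2,6,6-trimethylcyclohex-2-enone; the sense of induction of each TsDPEN catalyst is assigned by analogy with aryl ketones, and the two catalysts would simply be exchanged if it proved opposite.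

**Ring B vinyl iodide**

Step 1
Reactants: 1 ketoisophorone
Product: 2 (4R)-4-hydroxy-2,6,6-trimethylcyclohex-2-en-1-one
Conditions: Ru[(R,R)-TsDPEN](p-cymene) (amido complex, 1 mol %), i-PrOH, rt
Reagents that add atoms: none
Why: Noyori asymmetric transfer hydrogenation should reduce only the unhindered enone carbonyl C4 (C1 is flanked by the quaternary carbon and the methyl-bearing alkene carbon), and the (R,R) ligand is expected to set the carbinol stereocentre as R by the same CH/π-controlled hydride delivery that gives (R)-alcohols from aryl ketones.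

Step 2
Reactants: 2 (4R)-4-hydroxy-2,6,6-trimethylcyclohex-2-en-1-one
Product: 3 (4R)-4-[(tert-butyldimethylsilyl)oxy]-2,6,6-trimethylcyclohex-2-en-1-one
Conditions: TBSCl, imidazole, DMF, rt
Reagents that add atoms: tert-butyldimethylsilyl chloride, CC(C)(C)[Si](C)(C)Cl
Why: Imidazole-promoted silylation of the secondary alcohol masks the hydroxyl for the enolate chemistry that follows.

Step 3
Reactants: 3 silyloxy enone
Product: 4 (4S)-4-[(tert-butyldimethylsilyl)oxy]-2,2,6-trimethylcyclohexan-1-one (both C6 epimers)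
Conditions: H2 (1 atm), Pd/C (10 %), EtOAc, rt
Reagents that add atoms: none
Why: Heterogeneous catalytic hydrogenation should saturate the enone C=C without touching the hindered ketone or the silyl ether, and the new methyl-bearing stereocentre need not be controlled because step 4 makes that carbon trigonal again.

Step 4
Reactants: 4 saturated silyloxy ketone
Product: 6 (4S)-4-[(tert-butyldimethylsilyl)oxy]-2,6,6-trimethylcyclohex-1-en-1-yl trifluoromethanesulfonate, via lithium enolate 5 (not isolated)
Conditions: LiN(i-Pr)2, THF, −78 → 0 °C; PhNTf2, −78 °C → rt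
Reagents that add atoms: N-phenylbis(trifluoromethanesulfonimide), O=S(=O)(N(c1ccccc1)S(=O)(=O)C(F)(F)F)C(F)(F)F
Why: Enolisation can occur only at the single α-CH because the other α-carbon is quaternary, and O-sulfonylation of the enolate (enol triflate formation) gives the tetrasubstituted triflate regiospecifically.

Step 5
Reactants: 6 ring B enol triflate; 7 trimethylsilylacetylene
Product: 8 tert-butyldimethyl{[(1S)-3,5,5-trimethyl-4-[(trimethylsilyl)ethynyl]cyclohex-3-en-1-yl]oxy}silane
Conditions: PdCl2(PPh3)2 (5 mol %), CuI (10 mol %), Et3N, DMF, rt → 50 °C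
Reagents that add atoms: none
Why: Sonogashira coupling of an enol triflate with a terminal alkyne, for which hindered 2,6,6-trimethylcyclohexenyl triflates are established partners.

Step 6
Reactants: 8 ring B silylated enyne
Product: 9 (1S)-4-ethynyl-3,5,5-trimethylcyclohex-3-en-1-ol
Conditions: Bu4NF, THF, 0 °C → rt
Reagents that add atoms: none
Why: Fluoride-mediated desilylation cleaves the O–Si and the alkynyl C–Si bond in one operation and frees the hydroxyl that must direct the next step.

Step 7
Reactants: 9 ring B ethynylcyclohexenol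
Product: 10 (1R,3R,6R)-6-ethynyl-1,5,5-trimethyl-7-oxabicyclo[4.1.0]heptan-3-ol (epoxide oxygen cis to the hydroxyl)
Conditions: VO(acac)2 (5 mol %), t-BuOOH, toluene, rt → 40 °C
Reagents that add atoms: tert-butyl hydroperoxide, CC(C)(C)OO
Why: Vanadium-catalysed hydroxyl-directed epoxidation of a homoallylic cyclohex-3-enol, in which the vanadate ester of the pseudoaxial hydroxyl delivers the peroxide oxygen to its own face, so the two new stereocentres (ring B C5 and C6) should carry the epoxide oxygen cis to the carbinol oxygen.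

Step 8
Reactants: 10 syn-epoxy alcohol
Product: 11 (1R,2S,4R)-1-ethynyl-2,6,6-trimethylcyclohexane-1,2,4-triol
Conditions: HClO4 (aq., 5 %), THF, 0 °C → rt
Reagents that add atoms: water, O
Why: Acid-catalysed epoxide hydrolysis should occur by trans-diaxial (Fürst–Plattner) attack of water at ring B C5, the tertiary carbon remote from the inductively deactivating ethynyl group and from the neopentyl-like C6, which inverts C5 and retains C6 (5-OH trans and 6-OH cis to the 3-OH), whereas opening at C6 would need a chair with three syn-axial groups.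

Step 9
Reactants: 11 ring B ethynyl triol
Product: 12 (1R,2S,4R)-4-[(tert-butyldimethylsilyl)oxy]-1-ethynyl-2,6,6-trimethylcyclohexane-1,2-diol
Conditions: TBSCl, imidazole, DMF, rt
Reagents that add atoms: tert-butyldimethylsilyl chloride, CC(C)(C)[Si](C)(C)Cl
Why: Silylation is selective for the secondary hydroxyl because the two tertiary hydroxyls are too hindered to react with TBSCl and imidazole.

Step 10
Reactants: 12 ring B ethynyl diol silyl ether
Product: 14 (1S,2S,4R)-4-[(tert-butyldimethylsilyl)oxy]-1-[(E)-2-iodoethenyl]-2,6,6-trimethylcyclohexane-1,2-diol, via vinylstannane 13 (not isolated)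
Conditions: Bu3SnH, PdCl2(PPh3)2 (2 mol %), THF, 0 °C; then I2, CH2Cl2, 0 °C
Reagents that add atoms: iodine, [I][I]
Why: Palladium-catalysed syn-hydrostannation of the terminal alkyne should place tin at the unhindered terminus (the fully substituted propargylic carbon blocks the internal position), and iododestannylation proceeds with retention to give the (E)-vinyl iodide.

**Alkynol fragment**

Step 11
Reactants: 15 3-methylbut-2-en-1-ol
Product: 16 tert-butyldimethyl[(3-methylbut-2-en-1-yl)oxy]silane
Conditions: TBSCl, imidazole, CH2Cl2, rt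
Reagents that add atoms: tert-butyldimethylsilyl chloride, CC(C)(C)[Si](C)(C)Cl
Why: Standard imidazole-promoted silylation of a primary alcohol.

Step 12
Reactants: 16 prenyl silyl ether
Product: 18 (2E)-4-[(tert-butyldimethylsilyl)oxy]-2-methylbut-2-enal, via allylic alcohol 17 (not isolated)
Conditions: SeO2 (cat.), t-BuOOH, CH2Cl2, rt; then MnO2, CH2Cl2, rt
Reagents that add atoms: tert-butyl hydroperoxide, CC(C)(C)OO (oxygen delivered through the catalytic carrier selenium dioxide, O=[Se]=O)
Why: Selenium dioxide allylic oxidation (ene reaction, then [2,3]-sigmatropic shift) functionalises the methyl group trans to the CH2O substituent to give the (E)-allylic alcohol with some enal, and MnO2 oxidation then converges the mixture on the enal.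

Step 13
Reactants: 18 (E)-silyloxy enal
Product: 19 tert-butyldimethyl{[(2E)-3-methylpenta-2,4-dien-1-yl]oxy}silane
Conditions: Ph3PCH3Br, KOt-Bu, THF, 0 °C
Reagents that add atoms: methyltriphenylphosphonium bromide, C[P+](c1ccccc1)(c1ccccc1)c1ccccc1.[Br-]
Why: Wittig methylenation with the non-stabilised ylide gives the terminal diene without disturbing the trisubstituted (E)-alkene.

Step 14
Reactants: 19 silyloxy diene
Product: 21 (3E)-5-[(tert-butyldimethylsilyl)oxy]-3-methylpent-3-en-1-ol, via alkylborane 20 (not isolated)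
Conditions: 9-BBN, THF, 0 °C → rt; then NaOH, H2O2, 0 °C
Reagents that add atoms: hydrogen peroxide, OO
Why: Hydroboration–oxidation, in which the bulky borane adds only to the monosubstituted terminal alkene with boron on the terminal carbon and oxidation with retention gives the primary homoallylic alcohol.

Step 15
Reactants: 21 homoallylic alcohol
Product: 22 (3E)-5-[(tert-butyldimethylsilyl)oxy]-3-methylpent-3-enal
Conditions: Dess–Martin periodinane, NaHCO3, CH2Cl2, 0 °C
Reagents that add atoms: none
Why: Dess–Martin oxidation under bicarbonate buffering should give the β,γ-unsaturated aldehyde without acid or base strong enough to move the alkene into conjugation, and the aldehyde is used at once.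

Step 16
Reactants: 22 β,γ-unsaturated aldehyde
Product: 23 (5E)-7-[(tert-butyldimethylsilyl)oxy]-5-methylhept-5-en-1-yn-3-ol (racemic)
Conditions: HC≡CMgBr, THF, −78 → 0 °C
Reagents that add atoms: ethynylmagnesium bromide, C#C[Mg]Br
Why: Grignard 1,2-addition of the weakly basic magnesium acetylide at low temperature should outrun enolisation of the aldehyde, and the new carbinol centre is formed as a racemate without consequence because step 18 oxidises it.

**Union and butenolide**

Step 17
Reactants: 14 ring B (E)-vinyl iodide; 23 alkynol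
Product: 24 ring B enynol (both carbinol epimers)
Conditions: PdCl2(PPh3)2 (5 mol %), CuI (10 mol %), Et3N, THF, rt
Reagents that add atoms: none
Why: Sonogashira coupling of a vinyl iodide with a terminal alkyne proceeds with retention of the (E)-geometry and tolerates the free hydroxyls.

Step 18
Reactants: 24 ring B enynol
Product: 25 ring B ynone
Conditions: MnO2, CH2Cl2, rt
Reagents that add atoms: none
Why: Activated MnO2 oxidises only the propargylic secondary alcohol (the tertiary alcohols and silyl ethers are inert) under neutral conditions that should leave the β,γ-alkene in place.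

Step 19
Reactants: 25 ring B ynone
Product: 26 ring B (Z)-β-iodo dienone
Conditions: NaI, AcOH, rt
Reagents that add atoms: sodium iodide, [Na+].[I-]
Why: Conjugate hydroiodination of an ynone, in which iodide adds to the β-alkyne carbon and the allenol is protonated anti, gives under kinetic control the (Z)-β-iodoenone with iodine cis to the ketone.

Step 20
Reactants: 26 ring B (Z)-β-iodo dienone
Product: 27 ring B ylidenebutenolide with silyloxy dienyl stub
Conditions: PdCl2(PPh3)2 (5 mol %), CO (1 atm), Et3N, DMF, rt → 40 °C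
Reagents that add atoms: carbon monoxide, [C-]#[O+]
Why: PdCl2(PPh3)2 is reduced in the flask to zerovalent palladium, which inserts into the C3–I bond of 26 with retention of the Z geometry, and migratory insertion of carbon monoxide forms the C2–C3 bond and gives an acylpalladium iodide held cis to the lactone C5 ketone. Triethylamine enolises the ketone toward the CH2 that is both allylic and α to the carbonyl (the other α-carbon, C4, is vinylic and cannot enolise, and γ-deprotonation of any conjugated isomer gives the same dienolate), and the enol oxygen acylates to form C2–O1, releasing zerovalent palladium and triethylammonium iodide. The closest known reaction type is the palladium-catalysed carbonylative lactonisation of (Z)-β-iodoenones to (Z)-γ-alkylidenebutenolides, to which this substrate class belongs. The butenolide closes by O-acylation of the enol in a five-membered ring closure (5-exo-trig attack on the acyl carbon), and no stereocentre is created. The step needs O- over C-acylation and a Z exocyclic alkene: O-acylation of the enol by the acylpalladium is the precedented course, and the Z isomer keeps the dienyl chain away from the C4 hydrogen and is also the thermodynamic isomer. The E vinylene holds the ring B C6 hydroxyl out of reach of the acylpalladium, and the other tertiary hydroxyl is too hindered and remote to compete.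

Step 21
Reactants: 27 ylidenebutenolide bis-silyl ether
Product: 28 ylidenebutenolide primary allylic alcohol
Conditions: HF·pyridine, pyridine, THF, 0 °C
Reagents that add atoms: none
Why: Selective desilylation, because buffered HF·pyridine cleaves the unhindered primary allylic silyl ether much faster than the secondary ring B silyl ether.

Step 22
Reactants: 28 ylidenebutenolide primary allylic alcohol
Product: 29 ylidenebutenolide dienal
Conditions: MnO2, CH2Cl2, rt
Reagents that add atoms: none
Why: MnO2 oxidation of the primary allylic alcohol gives the conjugated aldehyde, the ring B hydroxyls being tertiary or silylated.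

**Ring A phosphonium salt**

Step 23
Reactants: 1 ketoisophorone
Product: 30 (4S)-4-hydroxy-2,6,6-trimethylcyclohex-2-en-1-one
Conditions: Ru[(S,S)-TsDPEN](p-cymene) (amido complex, 1 mol %), i-PrOH, rt
Reagents that add atoms: none
Why: The same Noyori transfer hydrogenation as in step 1 with the mirror-image catalyst should set the carbinol stereocentre as S.

Step 24
Reactants: 30 (4S)-hydroxy enone
Product: 31 (4S)-4-[(tert-butyldimethylsilyl)oxy]-2,6,6-trimethylcyclohex-2-en-1-one
Conditions: TBSCl, imidazole, DMF, rt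
Reagents that add atoms: tert-butyldimethylsilyl chloride, CC(C)(C)[Si](C)(C)Cl
Why: Imidazole-promoted silylation of the secondary alcohol, as in step 2.

Step 25
Reactants: 31 (4S)-silyloxy enone
Product: 32 (4R)-4-[(tert-butyldimethylsilyl)oxy]-2,2,6-trimethylcyclohexan-1-one (both C6 epimers)
Conditions: H2 (1 atm), Pd/C (10 %), EtOAc, rt
Reagents that add atoms: none
Why: Catalytic hydrogenation of the enone C=C as in step 3, the uncontrolled methyl-bearing centre being erased in step 26.

Step 26
Reactants: 32 (4R)-silyloxy ketone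
Product: 34 (4R)-4-[(tert-butyldimethylsilyl)oxy]-2,6,6-trimethylcyclohex-1-en-1-yl trifluoromethanesulfonate, via lithium enolate 33 (not isolated)
Conditions: LiN(i-Pr)2, THF, −78 → 0 °C; PhNTf2, −78 °C → rt
Reagents that add atoms: N-phenylbis(trifluoromethanesulfonimide), O=S(=O)(N(c1ccccc1)S(=O)(=O)C(F)(F)F)C(F)(F)F
Why: Regiospecific enol triflate formation at the only enolisable α-carbon, as in step 4.

Step 27
Reactants: 34 ring A enol triflate; 35 (2E)-3-methylpent-2-en-4-yn-1-ol
Product: 36 (2E)-5-[(4R)-4-[(tert-butyldimethylsilyl)oxy]-2,6,6-trimethylcyclohex-1-en-1-yl]-3-methylpent-2-en-4-yn-1-ol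
Conditions: PdCl2(PPh3)2 (5 mol %), CuI (10 mol %), Et3N, DMF, rt → 50 °C
Reagents that add atoms: none
Why: Sonogashira coupling of the enol triflate with the terminal enyne alcohol, with retention of the (E)-alkene.

Step 28
Reactants: 36 ring A C15 enynol
Product: 37 ring A C15 enynal
Conditions: MnO2, CH2Cl2, rt
Reagents that add atoms: none
Why: MnO2 oxidation of the primary allylic alcohol to the conjugated aldehyde.

Step 29
Reactants: 37 ring A C15 enynal
Product: 38 ethyl (2E,4E)-7-[(4R)-4-[(tert-butyldimethylsilyl)oxy]-2,6,6-trimethylcyclohex-1-en-1-yl]-5-methylhepta-2,4-dien-6-ynoate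
Conditions: (EtO)2P(O)CH2CO2Et, NaH, THF, 0 °C → rt
Reagents that add atoms: triethyl phosphonoacetate, CCOC(=O)CP(=O)(OCC)OCC
Why: Horner–Wadsworth–Emmons olefination with a stabilised phosphonate anion should give the (E)-α,β-unsaturated ester.

Step 30
Reactants: 38 ring A C17 dienynoate
Product: 39 ring A C17 dienynol
Conditions: i-Bu2AlH, CH2Cl2, −78 °C
Reagents that add atoms: none
Why: Hydride 1,2-reduction of the conjugated ester to the allylic alcohol at low temperature leaves the silyl ether and the enyne untouched.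

Step 31
Reactants: 39 ring A C17 dienynol
Product: 41 ring A C17 tributylphosphonium bromide, via dienyl bromide 40 (not isolated)
Conditions: NBS, Me2S, CH2Cl2, −20 → 0 °C; then PBu3, MeCN, rt
Reagents that add atoms: N-bromosuccinimide, O=C1CCC(=O)N1Br; tributylphosphine, CCCCP(CCCC)CCCC
Why: Corey–Kim bromination converts the dienylic alcohol to the primary bromide under neutral conditions, and SN2 displacement by tributylphosphine gives the phosphonium salt.

**Endgame**

Step 32
Reactants: 29 ylidenebutenolide dienal; 41 ring A C17 tributylphosphonium bromide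
Product: 43 bis-silyl ether of the target, via phosphorus ylide 42 (not isolated)
Conditions: NaN(SiMe3)2, THF, −78 °C; then 29, −78 → 0 °C
Reagents that add atoms: none
Why: Wittig olefination, in which allylic tributylphosphonium ylides are expected to give mainly the (E)-alkene because their addition to aldehydes equilibrates before collapse, the ylide being formed at low temperature with a non-nucleophilic base to spare the enol lactone.

Step 33
Reactants: 43 bis-silyl ether of the target
Product: 44 target CNP0163979.2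
Conditions: HF·pyridine, pyridine, THF, 0 °C → rt
Reagents that add atoms: none
Why: Fluoride desilylation with buffered HF·pyridine removes both secondary silyl ethers under non-basic conditions that should leave the ylidenebutenolide and the polyene untouched.

**Compound list**

1 | ketoisophorone (2,6,6-trimethylcyclohex-2-ene-1,4-dione) | CC1=CC(=O)CC(C)(C)C1=O | starting material
2 | (4R)-4-hydroxy-2,6,6-trimethylcyclohex-2-en-1-one | CC1=C[C@H](O)CC(C)(C)C1=O | intermediate
3 | (4R)-4-[(tert-butyldimethylsilyl)oxy]-2,6,6-trimethylcyclohex-2-en-1-one | CC1=C[C@H](O[Si](C)(C)C(C)(C)C)CC(C)(C)C1=O | intermediate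
4 | (4S)-4-[(tert-butyldimethylsilyl)oxy]-2,2,6-trimethylcyclohexan-1-one, both C6 epimers | CC1C[C@H](O[Si](C)(C)C(C)(C)C)CC(C)(C)C1=O | intermediate
5 | lithium enolate of 4 | CC1=C([O-])C(C)(C)C[C@@H](O[Si](C)(C)C(C)(C)C)C1.[Li+] | intermediate
6 | (4S)-4-[(tert-butyldimethylsilyl)oxy]-2,6,6-trimethylcyclohex-1-en-1-yl trifluoromethanesulfonate | CC1=C(OS(=O)(=O)C(F)(F)F)C(C)(C)C[C@@H](O[Si](C)(C)C(C)(C)C)C1 | intermediate
7 | trimethylsilylacetylene | C#C[Si](C)(C)C | starting material
8 | tert-butyldimethyl{[(1S)-3,5,5-trimethyl-4-[(trimethylsilyl)ethynyl]cyclohex-3-en-1-yl]oxy}silane | CC1=C(C#C[Si](C)(C)C)C(C)(C)C[C@@H](O[Si](C)(C)C(C)(C)C)C1 | intermediate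
9 | (1S)-4-ethynyl-3,5,5-trimethylcyclohex-3-en-1-ol | CC1=C(C#C)C(C)(C)C[C@@H](O)C1 | intermediate
10 | (1R,3R,6R)-6-ethynyl-1,5,5-trimethyl-7-oxabicyclo[4.1.0]heptan-3-ol (epoxide oxygen cis to OH) | C#C[C@]12C(C)(C)C[C@@H](O)C[C@@]1(C)O2 | intermediate
11 | (1R,2S,4R)-1-ethynyl-2,6,6-trimethylcyclohexane-1,2,4-triol | C#C[C@]1(O)C(C)(C)C[C@@H](O)C[C@]1(C)O | intermediate
12 | (1R,2S,4R)-4-[(tert-butyldimethylsilyl)oxy]-1-ethynyl-2,6,6-trimethylcyclohexane-1,2-diol | C#C[C@]1(O)C(C)(C)C[C@@H](O[Si](C)(C)C(C)(C)C)C[C@]1(C)O | intermediate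
13 | (1S,2S,4R)-4-[(tert-butyldimethylsilyl)oxy]-2,6,6-trimethyl-1-[(E)-2-(tributylstannyl)ethenyl]cyclohexane-1,2-diol | CCCC[Sn](CCCC)(CCCC)/C=C/[C@]1(O)C(C)(C)C[C@@H](O[Si](C)(C)C(C)(C)C)C[C@]1(C)O | intermediate
14 | (1S,2S,4R)-4-[(tert-butyldimethylsilyl)oxy]-1-[(E)-2-iodoethenyl]-2,6,6-trimethylcyclohexane-1,2-diol | I/C=C/[C@]1(O)C(C)(C)C[C@@H](O[Si](C)(C)C(C)(C)C)C[C@]1(C)O | intermediate
15 | 3-methylbut-2-en-1-ol | CC(C)=CCO | starting material
16 | tert-butyldimethyl[(3-methylbut-2-en-1-yl)oxy]silane | CC(C)=CCO[Si](C)(C)C(C)(C)C | intermediate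
17 | (2E)-4-[(tert-butyldimethylsilyl)oxy]-2-methylbut-2-en-1-ol | CC(C)(C)[Si](C)(C)OC/C=C(C)/CO | intermediate
18 | (2E)-4-[(tert-butyldimethylsilyl)oxy]-2-methylbut-2-enal | CC(C)(C)[Si](C)(C)OC/C=C(C)/C=O | intermediate
19 | tert-butyldimethyl{[(2E)-3-methylpenta-2,4-dien-1-yl]oxy}silane | CC(C)(C)[Si](C)(C)OC/C=C(C)/C=C | intermediate
20 | 9-[(3E)-5-[(tert-butyldimethylsilyl)oxy]-3-methylpent-3-en-1-yl]-9-borabicyclo[3.3.1]nonane | CC(C)(C)[Si](C)(C)OC/C=C(C)/CCB1C2CCCC1CCC2 | intermediate
21 | (3E)-5-[(tert-butyldimethylsilyl)oxy]-3-methylpent-3-en-1-ol | CC(C)(C)[Si](C)(C)OC/C=C(C)/CCO | intermediate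
22 | (3E)-5-[(tert-butyldimethylsilyl)oxy]-3-methylpent-3-enal | CC(C)(C)[Si](C)(C)OC/C=C(C)/CC=O | intermediate
23 | (5E)-7-[(tert-butyldimethylsilyl)oxy]-5-methylhept-5-en-1-yn-3-ol, racemic | CC(C)(C)[Si](C)(C)OC/C=C(C)/CC(O)C#C | intermediate
24 | (1E,7E)-9-[(tert-butyldimethylsilyl)oxy]-1-[(1S,2S,4R)-4-[(tert-butyldimethylsilyl)oxy]-1,2-dihydroxy-2,6,6-trimethylcyclohexyl]-7-methylnona-1,7-dien-3-yn-5-ol, both C5 epimers | CC(C)(C)[Si](C)(C)OC/C=C(C)/CC(O)C#C/C=C/[C@]1(O)C(C)(C)C[C@@H](O[Si](C)(C)C(C)(C)C)C[C@]1(C)O | intermediate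
25 | (1E,7E)-9-[(tert-butyldimethylsilyl)oxy]-1-[(1S,2S,4R)-4-[(tert-butyldimethylsilyl)oxy]-1,2-dihydroxy-2,6,6-trimethylcyclohexyl]-7-methylnona-1,7-dien-3-yn-5-one | CC(C)(C)[Si](C)(C)OC/C=C(C)/CC(=O)C#C/C=C/[C@]1(O)C(C)(C)C[C@@H](O[Si](C)(C)C(C)(C)C)C[C@]1(C)O | intermediate
26 | (1E,3Z,7E)-9-[(tert-butyldimethylsilyl)oxy]-1-[(1S,2S,4R)-4-[(tert-butyldimethylsilyl)oxy]-1,2-dihydroxy-2,6,6-trimethylcyclohexyl]-3-iodo-7-methylnona-1,3,7-trien-5-one | CC(C)(C)[Si](C)(C)OC/C=C(C)/CC(=O)/C=C(\I)/C=C/[C@]1(O)C(C)(C)C[C@@H](O[Si](C)(C)C(C)(C)C)C[C@]1(C)O | intermediate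
27 | (5Z)-5-[(2E)-4-[(tert-butyldimethylsilyl)oxy]-2-methylbut-2-en-1-ylidene]-3-[(E)-2-[(1S,2S,4R)-4-[(tert-butyldimethylsilyl)oxy]-1,2-dihydroxy-2,6,6-trimethylcyclohexyl]ethenyl]furan-2(5H)-one | CC(C)(C)[Si](C)(C)OC/C=C(C)/C=C1C=C(/C=C/[C@]2(O)C(C)(C)C[C@@H](O[Si](C)(C)C(C)(C)C)C[C@]2(C)O)C(=O)O/1 | intermediate
28 | (5Z)-3-[(E)-2-[(1S,2S,4R)-4-[(tert-butyldimethylsilyl)oxy]-1,2-dihydroxy-2,6,6-trimethylcyclohexyl]ethenyl]-5-[(2E)-4-hydroxy-2-methylbut-2-en-1-ylidene]furan-2(5H)-one | OC/C=C(C)/C=C1C=C(/C=C/[C@]2(O)C(C)(C)C[C@@H](O[Si](C)(C)C(C)(C)C)C[C@]2(C)O)C(=O)O/1 | intermediate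
29 | (2E,4Z)-4-[4-[(E)-2-[(1S,2S,4R)-4-[(tert-butyldimethylsilyl)oxy]-1,2-dihydroxy-2,6,6-trimethylcyclohexyl]ethenyl]-5-oxofuran-2(5H)-ylidene]-3-methylbut-2-enal | O=C/C=C(C)/C=C1C=C(/C=C/[C@]2(O)C(C)(C)C[C@@H](O[Si](C)(C)C(C)(C)C)C[C@]2(C)O)C(=O)O/1 | intermediate
30 | (4S)-4-hydroxy-2,6,6-trimethylcyclohex-2-en-1-one | CC1=C[C@@H](O)CC(C)(C)C1=O | intermediate
31 | (4S)-4-[(tert-butyldimethylsilyl)oxy]-2,6,6-trimethylcyclohex-2-en-1-one | CC1=C[C@@H](O[Si](C)(C)C(C)(C)C)CC(C)(C)C1=O | intermediate
32 | (4R)-4-[(tert-butyldimethylsilyl)oxy]-2,2,6-trimethylcyclohexan-1-one, both C6 epimers | CC1C[C@@H](O[Si](C)(C)C(C)(C)C)CC(C)(C)C1=O | intermediate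
33 | lithium enolate of 32 | CC1=C([O-])C(C)(C)C[C@H](O[Si](C)(C)C(C)(C)C)C1.[Li+] | intermediate
34 | (4R)-4-[(tert-butyldimethylsilyl)oxy]-2,6,6-trimethylcyclohex-1-en-1-yl trifluoromethanesulfonate | CC1=C(OS(=O)(=O)C(F)(F)F)C(C)(C)C[C@H](O[Si](C)(C)C(C)(C)C)C1 | intermediate
35 | (2E)-3-methylpent-2-en-4-yn-1-ol | C#C/C(C)=C/CO | starting material
36 | (2E)-5-[(4R)-4-[(tert-butyldimethylsilyl)oxy]-2,6,6-trimethylcyclohex-1-en-1-yl]-3-methylpent-2-en-4-yn-1-ol | CC1=C(C#C/C(C)=C/CO)C(C)(C)C[C@H](O[Si](C)(C)C(C)(C)C)C1 | intermediate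
37 | (2E)-5-[(4R)-4-[(tert-butyldimethylsilyl)oxy]-2,6,6-trimethylcyclohex-1-en-1-yl]-3-methylpent-2-en-4-ynal | CC1=C(C#C/C(C)=C/C=O)C(C)(C)C[C@H](O[Si](C)(C)C(C)(C)C)C1 | intermediate
38 | ethyl (2E,4E)-7-[(4R)-4-[(tert-butyldimethylsilyl)oxy]-2,6,6-trimethylcyclohex-1-en-1-yl]-5-methylhepta-2,4-dien-6-ynoate | CC1=C(C#C/C(C)=C/C=C/C(=O)OCC)C(C)(C)C[C@H](O[Si](C)(C)C(C)(C)C)C1 | intermediate
39 | (2E,4E)-7-[(4R)-4-[(tert-butyldimethylsilyl)oxy]-2,6,6-trimethylcyclohex-1-en-1-yl]-5-methylhepta-2,4-dien-6-yn-1-ol | CC1=C(C#C/C(C)=C/C=C/CO)C(C)(C)C[C@H](O[Si](C)(C)C(C)(C)C)C1 | intermediate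
40 | {[(4R)-4-[(1E,3E)-7-bromo-3-methylhepta-3,5-dien-1-yn-1-yl]-3,5,5-trimethylcyclohex-3-en-1-yl]oxy}(tert-butyl)dimethylsilane (bromide of 39) | CC1=C(C#C/C(C)=C/C=C/CBr)C(C)(C)C[C@H](O[Si](C)(C)C(C)(C)C)C1 | intermediate
41 | tributyl[(2E,4E)-7-[(4R)-4-[(tert-butyldimethylsilyl)oxy]-2,6,6-trimethylcyclohex-1-en-1-yl]-5-methylhepta-2,4-dien-6-yn-1-yl]phosphonium bromide | CC1=C(C#C/C(C)=C/C=C/C[P+](CCCC)(CCCC)CCCC)C(C)(C)C[C@H](O[Si](C)(C)C(C)(C)C)C1.[Br-] | intermediate
42 | phosphorus ylide of 41 | CC1=C(C#C/C(C)=C/C=C/C=P(CCCC)(CCCC)CCCC)C(C)(C)C[C@H](O[Si](C)(C)C(C)(C)C)C1 | intermediate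
43 | bis(tert-butyldimethylsilyl) ether of the target (ring A O3 and ring B O3 silylated) | CC1=C(C#C/C(C)=C/C=C/C=C/C=C(C)/C=C2C=C(/C=C/[C@]3(O)C(C)(C)C[C@@H](O[Si](C)(C)C(C)(C)C)C[C@]3(C)O)C(=O)O/2)C(C)(C)C[C@H](O[Si](C)(C)C(C)(C)C)C1 | intermediate
44 | CNP0163979.2: (5Z)-ylidenebutenolide carrying the (E)-vinyl ring B triol (1S,2S,4R) at C3 and the all-E pentaenynyl chain ending in the (4R)-hydroxy ring A | CC1=C(C#C/C(C)=C/C=C/C=C/C=C(C)/C=C2C=C(/C=C/[C@]3(O)C(C)(C)C[C@@H](O)C[C@]3(C)O)C(=O)O/2)C(C)(C)C[C@H](O)C1 | target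

Total step count: 33 steps.
Longest linear sequence: 18 steps (steps 1–10, 17–22, 32 and 33, from ketoisophorone through ring B).

**Steps most likely to fail**

Step 20 (key step). The enol may be acylated at carbon, the acylpalladium may be captured by another nucleophile before the enol oxygen reaches it, or the iodoenone may isomerise from Z to E under the basic conditions before oxidative addition. The fallback sets out from 26 and returns at 27. Compound 26 is carbonylated in wet DMF (PdCl2(PPh3)2, CO, H2O, Et3N) so that water traps the acylpalladium. The resulting (Z)-4-oxo-2-enoic acid should close by addition of the carboxyl oxygen to the lactone C5 ketone to give hydroxybutenolide F1. Acetylation (Ac2O, pyridine) gives acetoxybutenolide F2, and DBU eliminates acetic acid across C5 and the activated CH2 to give 27. In this variant the ring closes through the C5–O1 bond and the exocyclic alkene is introduced afterwards.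

Step 8. Ionisation of the propargylic C6–O bond may compete with attack at C5 (wrong-site opening gives the C5,C6 bis-epimer), or the C5 cation may lose a proton.

Step 32. E selectivity at the new alkene may be incomplete, and the basic ylide may attack or isomerise the enol lactone. The fallback sets out from 29 and 37 and returns at 43. Takai iodo-olefination of 29 (CrCl2, CHI3, THF, 0 °C) gives (E)-iodotriene butenolide F3. The Takai-type stannyl olefination of enynal 37 (CrCl2, Bu3SnCHBr2, LiI, DMF) gives (E)-dienylstannane F4. Stille coupling (Pd2(dba)3, AsPh3, NMP, rt) joins them under neutral conditions to 43, with both alkene geometries fixed before the C(sp2)–C(sp2) bond is made.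

Further compounds
F1 | step 20 | hydroxybutenolide (5-hydroxy-5-[(2E)-4-silyloxy-2-methylbut-2-enyl] cyclic pseudo-acid, both C5 epimers) | CC(C)(C)[Si](C)(C)OC/C=C(C)/CC1(O)C=C(/C=C/[C@]2(O)C(C)(C)C[C@@H](O[Si](C)(C)C(C)(C)C)C[C@]2(C)O)C(=O)O1
F2 | step 20 | acetoxybutenolide (acetate of F1) | CC(C)(C)[Si](C)(C)OC/C=C(C)/CC1(OC(C)=O)C=C(/C=C/[C@]2(O)C(C)(C)C[C@@H](O[Si](C)(C)C(C)(C)C)C[C@]2(C)O)C(=O)O1
F3 | step 32 | (E)-iodotriene butenolide | I/C=C/C=C(C)/C=C1C=C(/C=C/[C@]2(O)C(C)(C)C[C@@H](O[Si](C)(C)C(C)(C)C)C[C@]2(C)O)C(=O)O/1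
F4 | step 32 | ring A (E)-dienylstannane | CC1=C(C#C/C(C)=C/C=C/[Sn](CCCC)(CCCC)CCCC)C(C)(C)C[C@H](O[Si](C)(C)C(C)(C)C)C1
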